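**Retrosynthetic overview** (hydroazulene numbering: C1–C3, C3a, C4–C8, C8a)
1. Target ⇐ the 4α-aroyloxy group from hydroxyl-directed reduction of a C4 ketone and acylation; the 8β-isovalerate from Mitsunobu inversion of the equatorial 8α-alcohol.
2. C3 carbinol ⇐ hydride opening of the β-epoxide of a C2=C3 cyclopentene. This five-membered ring (C1, C2, C3, C3a, C8a) ⇐ ring-closing metathesis, made possible by an allyl group on C8a and a 1-isopropylvinyl group on C3a that stand trans on neighbouring carbons of the seven-membered ring, so that closure joins C2 to C3 and touches neither ring-fusion atom.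
3. That diene ⇐ one anti-selective three-component coupling (alkenyl nucleophile to C3a, allyl electrophile to C8a) on (S)-4-silyloxy-2,6-dimethylcyclohepta-2,6-dienone.
4. Dienone ⇐ tropone: hydride dearomatization, methyl addition, singlet-oxygen [4+2] cycloaddition, enantioselective Kornblum–DeLaMare desymmetrization, α-methylation.
5. Ring order: the seven-membered ring is the tropone ring and comes first; the five-membered ring is closed last.

Key step: step 9

Remark: endoperoxide 5 is expected as two meso epimers at the acetoxy-bearing carbon that both converge on 7, so one epimer is drawn; the cinchona pseudoenantiomer that gives (S)-7 is the one used; 2-bromo-3-methylbut-1-ene and 4-acetoxybenzoyl chloride are taken as purchasable.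

**Step 1**
Reactants: 1 tropone
Product: 2 cyclohepta-3,5-dien-1-one
Conditions: LiAlH4 (0.3 equiv), Et2O, 0 °C; AcOH, H2O quench
Reagents that add atoms: none
Why: 1,8-conjugate hydride addition to the tropone and kinetic α-protonation of the dienolate on work-up (hydride dearomatization) should give the deconjugated dienone with all seven ring carbons in place.

**Step 2**
Reactants: 2 cyclohepta-3,5-dien-1-one
Product: 4 1-methylcyclohepta-3,5-dien-1-yl acetate, via bromomagnesium alkoxide 3 (not isolated)
Conditions: MeMgBr, LaCl3·2LiCl (0.3 equiv), THF, 0 °C; then Ac2O, 0 °C → rt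
Reagents that add atoms: methylmagnesium bromide (C[Mg]Br); acetic anhydride (CC(=O)OC(C)=O)
Why: lanthanum-assisted Grignard 1,2-addition suppresses enolization of the doubly allylic ketone, and O-acylation of the tertiary alkoxide in the flask installs the leaving group for the later elimination.

**Step 3**
Reactants: 4 1-methylcyclohepta-3,5-dien-1-yl acetate
Product: 5 meso-3-methyl-6,7-dioxabicyclo[3.2.2]non-8-en-3-yl acetate
Conditions: O2, tetraphenylporphyrin (cat.), visible light, CH2Cl2, −20 °C
Reagents that add atoms: dioxygen (O=O)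
Why: [4+2] cycloaddition of singlet oxygen to the s-cis 1,3-diene gives the meso endoperoxide, whose two bridgehead C–H bonds are enantiotopic.

**Step 4**
Reactants: 5 meso endoperoxide
Product: 7 (S)-4-hydroxy-6-methylcyclohepta-2,6-dien-1-one, via acetoxy hydroxy enone 6 (not isolated)
Conditions: 9-O-acetylcupreidine (10 mol %), CH2Cl2, rt; then Et3N, rt
Reagents that add atoms: none
Why: enantioselective Kornblum–DeLaMare rearrangement, in which the chiral amine removes one of the two enantiotopic bridgehead protons and so sets the carbinol centre, followed by E1cB loss of acetic acid from the β-acetoxy ketone, which puts the methyl-bearing double bond in conjugation with the new ketone.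

**Step 5**
Reactants: 7 (S)-4-hydroxy-6-methylcyclohepta-2,6-dien-1-one
Product: 8 (S)-4-[(tert-butyldimethylsilyl)oxy]-6-methylcyclohepta-2,6-dien-1-one
Conditions: TBSCl, imidazole, DMF, 0 °C → rt
Reagents that add atoms: tert-butyldimethylsilyl chloride (CC(C)(C)[Si](C)(C)Cl)
Why: silyl ether formation at the secondary allylic alcohol; the bulky ether later steers the conjugate addition to the opposite face.

**Step 6**
Reactants: 8 silyl ether
Product: 9 (S)-4-[(tert-butyldimethylsilyl)oxy]-2-iodo-6-methylcyclohepta-2,6-dien-1-one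
Conditions: I2, pyridine, CH2Cl2, 0 °C → rt
Reagents that add atoms: iodine (II)
Why: amine-mediated α-iodination of an enone (Baylis–Hillman-type addition, iodination, elimination) should occur only at the enone whose β-carbon is unsubstituted, because pyridine does not add to the β-methyl enone.

**Step 7**
Reactants: 9 α-iodo dienone
Product: 10 (S)-4-[(tert-butyldimethylsilyl)oxy]-2,6-dimethylcyclohepta-2,6-dien-1-one
Conditions: MeZnCl, Pd(PPh3)4 (5 mol %), THF, rt
Reagents that add atoms: methylzinc chloride (C[Zn]Cl)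
Why: Negishi cross-coupling of the α-iodoenone places the future angular methyl group on C2 of the dienone (C8a of the target).

**Step 8**
Reactants: 10 (S)-4-[(tert-butyldimethylsilyl)oxy]-2,6-dimethylcyclohepta-2,6-dien-1-one
Product: 12 (2S,3S,4S)-4-[(tert-butyldimethylsilyl)oxy]-2,6-dimethyl-3-(3-methylbut-1-en-2-yl)-2-(prop-2-en-1-yl)cyclohept-6-en-1-one, via bromomagnesium enolate 11 (not isolated)
Conditions: CH2=C(i-Pr)MgBr (from 2-bromo-3-methylbut-1-ene, Mg, THF), CuBr·SMe2 (20 mol %), THF, −78 → −40 °C; then allyl iodide, HMPA, −40 → 0 °C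
Reagents that add atoms: (3-methylbut-1-en-2-yl)magnesium bromide (CC(C)C(=C)[Mg]Br); allyl iodide (C=CCI)
Why: copper-catalysed conjugate addition goes to the less substituted β-carbon anti to the C4 silyloxy group, and C-allylation of the regiodefined tetrasubstituted enolate anti to the new alkenyl group (three-component vicinal difunctionalization of an enone) sets the quaternary centre with allyl and alkenyl trans.

**Step 9**
Reactants: 12 allyl/1-isopropylvinyl cycloheptenone
Product: 13 (3aS,4S,8aS)-4-[(tert-butyldimethylsilyl)oxy]-6,8a-dimethyl-3-(propan-2-yl)-3a,4,5,8a-tetrahydroazulen-8(1H)-one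
Conditions: second-generation Grubbs catalyst (H2IMes)(PCy3)Cl2Ru=CHPh (5 mol %), toluene (0.005 M), 80 °C
Reagents that add atoms: none
Why: The ruthenium alkylidene loads on the unhindered allyl terminus, adds intramolecularly across the 1,1-disubstituted 1-isopropylvinyl group to a ruthenacyclobutane and cycloreverts, releasing ethylene and the C2=C3 double bond (Chauvin mechanism). The closest known reaction type is ring-closing metathesis of a 1,6-diene to a trisubstituted cyclopentene. The five-membered ring is closed by joining C2 to C3, neither of which is a ring-fusion atom, so the trans relation of C3a and C8a from step 8 passes unchanged into a trans-fused hydroazulene, which no closure at a fusion atom could give. No stereocentre is formed; the new olefin is the handle through which oxygen is later brought to C3 from the β face, giving the isopropyl group cis to the angular methyl, an arrangement that ring closure onto a C3 carbonyl would not give. The step needs chemoselectivity against the C6=C7 olefin, secured because that olefin is trisubstituted, conjugated to the ketone and can only give a strained ring. It also needs cyclization to outrun dimerization, secured by the quaternary C8a (gem-disubstituent effect) and high dilution.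

**Step 10**
Reactants: 13 bicyclic dienone
Product: 14 (2R,3S,3aS,4S,8aS)-2,3-epoxide of 13, epoxide oxygen on the face of H-3a and anti to the 8a-methyl
Conditions: mCPBA, NaHCO3, CH2Cl2, 0 °C
Reagents that add atoms: 3-chloroperoxybenzoic acid (OOC(=O)c1cccc(Cl)c1)
Why: Prilezhaev epoxidation selects the electron-rich trisubstituted cyclopentene over the deactivated enone olefin and should attack the β face, because the α face is covered by the axial angular methyl group.

**Step 11**
Reactants: 14 epoxy enone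
Product: 16 (3S,3aS,4S,8S,8aS)-4-[(tert-butyldimethylsilyl)oxy]-6,8a-dimethyl-3-(propan-2-yl)-1,2,3,3a,4,5,8,8a-octahydroazulene-3,8-diol, via epoxy alcohol 15 (not isolated)
Conditions: LiAlH4, THF, 0 → 60 °C; Fieser work-up (H2O, aq. NaOH)
Reagents that add atoms: none
Why: 1,2-reduction of the β,β-disubstituted enone by axial hydride attack anti to the angular methyl gives the equatorial 8α-alcohol, and SN2 hydride opening of the trisubstituted epoxide at the less substituted C2 leaves the tertiary 3β-alcohol with the isopropyl group cis to the angular methyl.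

**Step 12**
Reactants: 16 diol
Product: 17 (3S,3aS,4S,8R,8aS)-4-[(tert-butyldimethylsilyl)oxy]-3-hydroxy-6,8a-dimethyl-3-(propan-2-yl)-1,2,3,3a,4,5,8,8a-octahydroazulen-8-yl 3-methylbutanoate
Conditions: 3-methylbutanoic acid, PPh3, DIAD, toluene, 0 °C → rt
Reagents that add atoms: 3-methylbutanoic acid (CC(C)CC(O)=O)
Why: Mitsunobu esterification of the secondary allylic alcohol proceeds with inversion at C8 and so places the isovalerate trans to the angular methyl; the tertiary alcohol is not activated.

**Step 13**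
Reactants: 17 silyl ether ester
Product: 18 (3S,3aS,4S,8R,8aS)-3,4-dihydroxy-6,8a-dimethyl-3-(propan-2-yl)-1,2,3,3a,4,5,8,8a-octahydroazulen-8-yl 3-methylbutanoate
Conditions: HF·pyridine, pyridine, THF, 0 °C → rt
Reagents that add atoms: none
Why: buffered fluoride cleavage of the silyl ether frees the 4β-alcohol without touching the allylic ester.

**Step 14**
Reactants: 18 diol ester
Product: 19 (3S,3aR,8R,8aS)-3-hydroxy-6,8a-dimethyl-4-oxo-3-(propan-2-yl)-1,2,3,3a,4,5,8,8a-octahydroazulen-8-yl 3-methylbutanoate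
Conditions: Dess–Martin periodinane, NaHCO3, CH2Cl2, 0 °C → rt
Reagents that add atoms: none
Why: Dess–Martin oxidation of the secondary alcohol under buffered, non-enolizing conditions should keep the β,γ-unsaturated β-hydroxy ketone from conjugating or undergoing retro-aldol cleavage.

**Step 15**
Reactants: 19 β-hydroxy ketone
Product: 20 (3S,3aS,4R,8R,8aS)-3,4-dihydroxy-6,8a-dimethyl-3-(propan-2-yl)-1,2,3,3a,4,5,8,8a-octahydroazulen-8-yl 3-methylbutanoate
Conditions: Me4NBH(OAc)3, MeCN/AcOH (1:1), −30 °C
Reagents that add atoms: none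
Why: Evans–Saksena reduction delivers hydride within the boron complex of the 3β-hydroxyl to the β face of the ketone, the α face being blocked by the syn-axial angular methyl, and gives the anti-1,3-diol, that is the axial 4α-alcohol.

**Step 16**
Reactants: 20 anti-diol ester
Product: 21 (3S,3aS,4R,8R,8aS)-3-hydroxy-6,8a-dimethyl-8-[(3-methylbutanoyl)oxy]-3-(propan-2-yl)-1,2,3,3a,4,5,8,8a-octahydroazulen-4-yl 4-acetoxybenzoate
Conditions: 4-acetoxybenzoyl chloride, Et3N, DMAP (cat.), CH2Cl2, rt
Reagents that add atoms: 4-acetoxybenzoyl chloride (CC(=O)Oc1ccc(cc1)C(Cl)=O)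
Why: DMAP-catalysed acylation takes the secondary alcohol only, the tertiary alcohol being too hindered, and the phenol is carried as its acetate to prevent self-condensation.

**Step 17**
Reactants: 21 aryl acetate
Product: 22 target, (3S,3aS,4R,8R,8aS)-3-hydroxy-6,8a-dimethyl-8-[(3-methylbutanoyl)oxy]-3-(propan-2-yl)-1,2,3,3a,4,5,8,8a-octahydroazulen-4-yl 4-hydroxybenzoate
Conditions: NH3 (2 M in MeOH), 0 °C
Reagents that add atoms: none
Why: chemoselective aminolysis of the activated aryl acetate should free the phenol much faster than ammonia attacks the two hindered esters of secondary alcohols.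

**Compound list**
1 | tropone (cyclohepta-2,4,6-trien-1-one) | O=C1C=CC=CC=C1 | starting material
2 | cyclohepta-3,5-dien-1-one | O=C1CC=CC=CC1 | intermediate
3 | bromomagnesium 1-methylcyclohepta-3,5-dien-1-olate | CC1([O-])CC=CC=CC1.[Mg+2].[Br-] | intermediate (not isolated)
4 | 1-methylcyclohepta-3,5-dien-1-yl acetate | CC(=O)OC1(C)CC=CC=CC1 | intermediate
5 | meso-(1R,5S)-3-methyl-6,7-dioxabicyclo[3.2.2]non-8-en-3-yl acetate, acetoxy anti to the O–O bridge (drawn epimer) | CC(=O)O[C@]1(C)C[C@@H]2C=C[C@H](C1)OO2 | intermediate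
6 | (1S,3S)-3-hydroxy-1-methyl-6-oxocyclohept-4-en-1-yl acetate | O=C1C=C[C@@H](O)C[C@](C)(OC(C)=O)C1 | intermediate (not isolated)
7 | (S)-4-hydroxy-6-methylcyclohepta-2,6-dien-1-one | O=C1C=C[C@@H](O)CC(C)=C1 | intermediate
8 | (S)-4-[(tert-butyldimethylsilyl)oxy]-6-methylcyclohepta-2,6-dien-1-one | O=C1C=C[C@@H](O[Si](C)(C)C(C)(C)C)CC(C)=C1 | intermediate
9 | (S)-4-[(tert-butyldimethylsilyl)oxy]-2-iodo-6-methylcyclohepta-2,6-dien-1-one | O=C1C(I)=C[C@@H](O[Si](C)(C)C(C)(C)C)CC(C)=C1 | intermediate
10 | (S)-4-[(tert-butyldimethylsilyl)oxy]-2,6-dimethylcyclohepta-2,6-dien-1-one | O=C1C(C)=C[C@@H](O[Si](C)(C)C(C)(C)C)CC(C)=C1 | intermediate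
11 | bromomagnesium (3S,4S)-4-[(tert-butyldimethylsilyl)oxy]-2,6-dimethyl-3-(3-methylbut-1-en-2-yl)cyclohepta-1,6-dien-1-olate | [O-]C1=C(C)[C@H](C(=C)C(C)C)[C@@H](O[Si](C)(C)C(C)(C)C)CC(C)=C1.[Mg+2].[Br-] | intermediate (not isolated)
12 | (2S,3S,4S)-4-[(tert-butyldimethylsilyl)oxy]-2,6-dimethyl-3-(3-methylbut-1-en-2-yl)-2-(prop-2-en-1-yl)cyclohept-6-en-1-one (allyl trans to alkenyl, alkenyl trans to silyloxy) | O=C1[C@@](C)(CC=C)[C@H](C(=C)C(C)C)[C@@H](O[Si](C)(C)C(C)(C)C)CC(C)=C1 | intermediate
13 | (3aS,4S,8aS)-4-[(tert-butyldimethylsilyl)oxy]-6,8a-dimethyl-3-(propan-2-yl)-3a,4,5,8a-tetrahydroazulen-8(1H)-one (trans-fused) | O=C1[C@@]2(C)CC=C(C(C)C)[C@@H]2[C@@H](O[Si](C)(C)C(C)(C)C)CC(C)=C1 | intermediate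
14 | (2R,3S,3aS,4S,8aS)-2,3-epoxide of 13, oxygen cis to H-3a and trans to the 8a-methyl | O=C1[C@@]2(C)C[C@H]3O[C@@]3(C(C)C)[C@@H]2[C@@H](O[Si](C)(C)C(C)(C)C)CC(C)=C1 | intermediate
15 | (8S)-8-hydroxy analogue of 14 (8-OH cis to the 8a-methyl) | CC1=C[C@H](O)[C@@]2(C)C[C@H]3O[C@@]3(C(C)C)[C@@H]2[C@@H](O[Si](C)(C)C(C)(C)C)C1 | intermediate (not isolated)
16 | (3S,3aS,4S,8S,8aS)-4-[(tert-butyldimethylsilyl)oxy]-6,8a-dimethyl-3-(propan-2-yl)-1,2,3,3a,4,5,8,8a-octahydroazulene-3,8-diol | CC1=C[C@H](O)[C@@]2(C)CC[C@](O)(C(C)C)[C@@H]2[C@@H](O[Si](C)(C)C(C)(C)C)C1 | intermediate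
17 | (3S,3aS,4S,8R,8aS)-4-[(tert-butyldimethylsilyl)oxy]-3-hydroxy-6,8a-dimethyl-3-(propan-2-yl)-1,2,3,3a,4,5,8,8a-octahydroazulen-8-yl 3-methylbutanoate | CC1=C[C@@H](OC(=O)CC(C)C)[C@@]2(C)CC[C@](O)(C(C)C)[C@@H]2[C@@H](O[Si](C)(C)C(C)(C)C)C1 | intermediate
18 | (3S,3aS,4S,8R,8aS)-3,4-dihydroxy-6,8a-dimethyl-3-(propan-2-yl)-1,2,3,3a,4,5,8,8a-octahydroazulen-8-yl 3-methylbutanoate | CC1=C[C@@H](OC(=O)CC(C)C)[C@@]2(C)CC[C@](O)(C(C)C)[C@@H]2[C@@H](O)C1 | intermediate
19 | (3S,3aR,8R,8aS)-3-hydroxy-6,8a-dimethyl-4-oxo-3-(propan-2-yl)-1,2,3,3a,4,5,8,8a-octahydroazulen-8-yl 3-methylbutanoate | CC1=C[C@@H](OC(=O)CC(C)C)[C@@]2(C)CC[C@](O)(C(C)C)[C@@H]2C(=O)C1 | intermediate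
20 | (3S,3aS,4R,8R,8aS)-3,4-dihydroxy-6,8a-dimethyl-3-(propan-2-yl)-1,2,3,3a,4,5,8,8a-octahydroazulen-8-yl 3-methylbutanoate | CC1=C[C@@H](OC(=O)CC(C)C)[C@@]2(C)CC[C@](O)(C(C)C)[C@@H]2[C@H](O)C1 | intermediate
21 | (3S,3aS,4R,8R,8aS)-3-hydroxy-6,8a-dimethyl-8-[(3-methylbutanoyl)oxy]-3-(propan-2-yl)-1,2,3,3a,4,5,8,8a-octahydroazulen-4-yl 4-acetoxybenzoate | CC1=C[C@@H](OC(=O)CC(C)C)[C@@]2(C)CC[C@](O)(C(C)C)[C@@H]2[C@H](OC(=O)c2ccc(OC(C)=O)cc2)C1 | intermediate
22 | (3S,3aS,4R,8R,8aS)-3-hydroxy-6,8a-dimethyl-8-[(3-methylbutanoyl)oxy]-3-(propan-2-yl)-1,2,3,3a,4,5,8,8a-octahydroazulen-4-yl 4-hydroxybenzoate | CC1=C[C@@H](OC(=O)CC(C)C)[C@@]2(C)CC[C@](O)(C(C)C)[C@@H]2[C@H](OC(=O)c2ccc(O)cc2)C1 | target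

**Total step count:** 17
**Longest linear sequence:** 17 steps (from tropone)

**Steps most likely to fail**

Step 8. The hindered alkenyl Grignard reagent may add 1,2 to the α-methyl enone, and the tetrasubstituted magnesium enolate may allylate slowly or on oxygen. The fallback sets out from 10 and comes back at 12. Conjugate addition is run with the stoichiometric cuprate [CH2=C(i-Pr)]2CuLi (from the alkenyllithium and CuI, Et2O, −78 °C), and the lithium enolate is trapped on oxygen with allyl chloroformate to give the allyl enol carbonate F1. Pd(PPh3)4-catalysed decarboxylative Tsuji allylation of F1 then forms the quaternary centre, the π-allylpalladium enolate pair recombining on the face opposite to the alkenyl group, and gives 12.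

Step 12. The allylic oxyphosphonium ion may ionize or react by the SN2′ path (loss of stereospecificity, elimination to a diene), and the C3 hydroxyl may close an ether onto C8. The fallback sets out from 16 and comes back at 17, and replaces substitution by a reagent-controlled reduction. MnO2 oxidation of the allylic alcohol gives the hydroxy enone F2. Oxazaborolidine-controlled reduction ((S)-2-methyl-CBS-oxazaborolidine, BH3·SMe2, the catalyst antipode being the one that delivers hydride to the α face) gives the 8β-alcohol F3. Acylation with 3-methylbutanoyl chloride (pyridine, DMAP) gives 17.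

Step 10. Facial selectivity of the peracid may be poor if the C4 silyl ether screens the β face of the cyclopentene. The fallback sets out from 13 and comes back at 14, and replaces steric control by hydroxyl direction. Desilylation (HF·pyridine) gives the homoallylic alcohol F4. Epoxidation with VO(acac)2 and t-BuOOH, which delivers oxygen syn to the 4β-hydroxyl, gives the β-epoxy alcohol F5. Resilylation (TBSOTf, 2,6-lutidine) gives 14.

**Further compounds**
F1 | step 8 | allyl (3S,4S)-4-[(tert-butyldimethylsilyl)oxy]-2,6-dimethyl-3-(3-methylbut-1-en-2-yl)cyclohepta-1,6-dien-1-yl carbonate | C=CCOC(=O)OC1=C(C)[C@H](C(=C)C(C)C)[C@@H](O[Si](C)(C)C(C)(C)C)CC(C)=C1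
F2 | step 12 | (3S,3aS,4S,8aS)-4-[(tert-butyldimethylsilyl)oxy]-3-hydroxy-6,8a-dimethyl-3-(propan-2-yl)-2,3,3a,4,5,8a-hexahydroazulen-8(1H)-one | CC1=CC(=O)[C@@]2(C)CC[C@](O)(C(C)C)[C@@H]2[C@@H](O[Si](C)(C)C(C)(C)C)C1
F3 | step 12 | (3S,3aS,4S,8R,8aS)-4-[(tert-butyldimethylsilyl)oxy]-6,8a-dimethyl-3-(propan-2-yl)-1,2,3,3a,4,5,8,8a-octahydroazulene-3,8-diol | CC1=C[C@@H](O)[C@@]2(C)CC[C@](O)(C(C)C)[C@@H]2[C@@H](O[Si](C)(C)C(C)(C)C)C1
F4 | step 10 | (3aS,4S,8aS)-4-hydroxy-6,8a-dimethyl-3-(propan-2-yl)-3a,4,5,8a-tetrahydroazulen-8(1H)-one | O=C1[C@@]2(C)CC=C(C(C)C)[C@@H]2[C@@H](O)CC(C)=C1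
F5 | step 10 | (2R,3S,3aS,4S,8aS)-2,3-epoxide of F4, oxygen cis to the 4-hydroxyl and H-3a | O=C1[C@@]2(C)C[C@H]3O[C@@]3(C(C)C)[C@@H]2[C@@H](O)CC(C)=C1
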